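**Retrosynthetic overview**

1. C5'–C6' is made last: an asymmetric Nozaki–Hiyama–Kishi coupling joins a C1'–C5' aryl aldehyde to a C6'–C16' (E)-vinyl iodide ketone; acetylation and desilylation finish.
2. Both E-trisubstituted alkenes come from Zr-catalysed syn-carboalumination of terminal alkynes (iodinolysis on one side, Pd benzylation of a bromomethyl arene from 2,6-dimethylhydroquinone on the other).
3. C7'–C12' with the C11' stereocentre comes from meso cis-2,6-dimethylcyclohexanone: chiral lithium amide deprotonation/O-triflation breaks the symmetry, the triflate is reduced and the ring alkene is ozonised to a keto aldehyde.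
4. The keto aldehyde takes the prenyl group by α-selective allylbarium addition (C12'–C13'); the methyl ketone becomes the terminal alkyne (C6'–C7').
5. Rings: none is formed; the benzene ring comes with the feedstock and the cyclohexane ring is only opened.

Assumption: ketone 1 is used as the pure cis isomer (commercial cis-rich mixture, equilibrated and purified), and the (S,S)-amide named below is taken as the antipode giving the (6S)-enolate (by analogy with 4-substituted cyclohexanones; the mirror-image reagent is used if a test run shows the opposite sense). The sulfonamide ligand of step 12 is used as the enantiomer that delivers the (5'S)-carbinol in a test run. Side-chain locants run from C1' (benzylic) to C16'.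

**Step 1**
Reactants: 1 cis-2,6-dimethylcyclohexanone (meso)
Product: 3 (S)-2,6-dimethylcyclohex-1-en-1-yl trifluoromethanesulfonate, via lithium enolate 2 (not isolated)
Conditions: (S,S)-[PhCH(Me)]2NH, n-BuLi, LiCl, THF, −78 °C; then PhNTf2, −78 → 0 °C
Reagents that add atoms: N-phenylbis(trifluoromethanesulfonimide) (PhNTf2), O=S(=O)(N(c1ccccc1)S(=O)(=O)C(F)(F)F)C(F)(F)F
Why: Enantioselective deprotonation of a meso ketone by a C2-symmetric chiral lithium amide (Simpkins–Koga type) removes one of the two enantiotopic α-hydrogens, so the untouched α-carbon becomes the (S)-stereocentre (later C11'), and O-triflation of the only possible, tetrasubstituted enolate fixes it.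

**Step 2**
Reactants: 3 (S)-2,6-dimethylcyclohex-1-en-1-yl trifluoromethanesulfonate
Product: 4 (S)-1,3-dimethylcyclohex-1-ene
Conditions: Pd(OAc)2 (2 mol%), PPh3, HCO2H, Bu3N, DMF, 60 °C
Reagents that add atoms: none
Why: Palladium-catalysed formate reduction of an enol triflate (oxidative addition, formate-to-hydride exchange with loss of CO2, reductive elimination) replaces OTf by H without touching the allylic stereocentre.

**Step 3**
Reactants: 4 (S)-1,3-dimethylcyclohex-1-ene
Product: 6 (S)-2-methyl-6-oxoheptanal, via ozonide 5 (not isolated)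
Conditions: O3, CH2Cl2, −78 °C; then PPh3, −78 °C → rt
Reagents that add atoms: ozone, [O-][O+]=O
Why: Ozonolysis with reductive work-up opens the ring alkene to a methyl ketone and an aldehyde, the stereocentre now sitting α to the aldehyde, and the neutral cold PPh3 work-up avoids its epimerisation.

**Step 4**
Reactants: 6 (S)-2-methyl-6-oxoheptanal; 7 1-chloro-3-methylbut-2-ene (prenyl chloride)
Product: 10 (6S)-6,10-dimethyl-7-[(triethylsilyl)oxy]undec-9-en-2-one (C7 epimers), via prenylbarium chloride 8 (not isolated), via barium alkoxide 9 (not isolated)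
Conditions: activated Ba (from BaI2 and lithium biphenylide, THF, rt), 7, THF, −78 °C; then 6 (slow addition), −78 °C; then TESCl, imidazole (cat.), −78 → 0 °C
Reagents that add atoms: chlorotriethylsilane (TESCl), CC[Si](Cl)(CC)CC
Why: Allylbarium reagents add to carbonyls at the unsubstituted α-terminus (Yamamoto α-selective allylation) and the aldehyde reacts far faster than the methyl ketone at −78 °C, giving the linear prenyl carbinol, which is silylated in the same pot; the new carbinol centre is left as a mixture because it is oxidised in step 7.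

**Step 5**
Reactants: 10 (6S)-6,10-dimethyl-7-[(triethylsilyl)oxy]undec-9-en-2-one
Product: 12 triethyl{[(6S)-6,10-dimethylundec-9-en-1-yn-7-yl]oxy}silane, via enol phosphate 11 (not isolated)
Conditions: LiN(iPr)2 (LDA, 1.1 equiv), THF, −78 °C; ClP(O)(OEt)2, −78 → 0 °C; LDA (2.3 equiv), −78 °C → rt; H2O
Reagents that add atoms: none
Why: Kinetic enolisation at the methyl group, O-phosphorylation and LDA-induced elimination (Negishi methyl ketone to terminal alkyne conversion) give the alkyne, and the stereocentre carries no acidic hydrogen at this stage.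

**Step 6**
Reactants: 12 triethyl{[(6S)-6,10-dimethylundec-9-en-1-yn-7-yl]oxy}silane
Product: 15 (1E,6S)-1-iodo-2,6,10-trimethylundeca-1,9-dien-7-ol (C7 epimers), via alkenylalane 13 (not isolated), via TES-protected vinyl iodide 14 (not isolated)
Conditions: Me3Al (2.5 equiv), Cp2ZrCl2 (25 mol%), CH2Cl2, 0 °C → rt; I2, THF, −30 → 0 °C; then 1 M HCl, THF, rt
Reagents that add atoms: trimethylaluminium (Me3Al), C[Al](C)C; iodine (I2), II
Why: Zirconium-catalysed syn-carboalumination (Negishi) puts Me on the internal and Al on the terminal alkyne carbon, iodinolysis with retention fixes the E geometry of the later C6'=C7' bond, and dilute acid removes the TES group; the prenyl alkene is inert.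

**Step 7**
Reactants: 15 (1E,6S)-1-iodo-2,6,10-trimethylundeca-1,9-dien-7-ol
Product: 16 (6S,10E)-11-iodo-2,6,10-trimethylundeca-2,10-dien-5-one
Conditions: Dess–Martin periodinane, NaHCO3, CH2Cl2, 0 °C → rt
Reagents that add atoms: none
Why: Buffered Dess–Martin oxidation converges both carbinol epimers to the β,γ-unsaturated ketone under non-enolising conditions, so the α-methyl stereocentre and the alkene position are kept.

**Step 8**
Reactants: 17 2,6-dimethylbenzene-1,4-diol (2,6-dimethylhydroquinone)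
Product: 18 [(2,6-dimethyl-1,4-phenylene)bis(oxy)]bis(tert-butyldimethylsilane)
Conditions: TBSCl (2.5 equiv), imidazole, DMF, rt → 50 °C
Reagents that add atoms: tert-butylchlorodimethylsilane (TBSCl), CC(C)(C)[Si](C)(C)Cl
Why: Imidazole-promoted silylation of both phenols masks the hydroquinone against the radical, organoaluminium and chromium steps.

**Step 9**
Reactants: 18 [(2,6-dimethyl-1,4-phenylene)bis(oxy)]bis(tert-butyldimethylsilane)
Product: 19 {[2-(bromomethyl)-6-methyl-1,4-phenylene]bis(oxy)}bis(tert-butyldimethylsilane)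
Conditions: NBS (1.0 equiv), AIBN (cat.), PhCF3, 80 °C
Reagents that add atoms: N-bromosuccinimide (NBS), O=C1CCC(=O)N1Br
Why: Wohl–Ziegler benzylic bromination with one equivalent of NBS in a non-polar solvent functionalises one of the two equivalent methyl groups (statistical mono-bromination; 18 is recovered and recycled).

**Step 10**
Reactants: 19 {[2-(bromomethyl)-6-methyl-1,4-phenylene]bis(oxy)}bis(tert-butyldimethylsilane); 20 but-3-yn-1-ol
Product: 22 (E)-5-[2,5-bis(tert-butyldimethylsilyloxy)-3-methylphenyl]-3-methylpent-3-en-1-ol, via alkenylalane 21 (not isolated)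
Conditions: 20, Me3Al (3 equiv), Cp2ZrCl2 (25 mol%), CH2Cl2, 0 °C → rt; volatiles removed; then 19, Pd(PPh3)4 (5 mol%), THF, rt; aq. potassium sodium tartrate
Reagents that add atoms: trimethylaluminium (Me3Al), C[Al](C)C
Why: Negishi syn-carboalumination of the homopropargylic aluminium alkoxide followed by palladium-catalysed alkenyl–benzyl cross-coupling with retention delivers the (E)-C2'=C3' alkene and the aryl–CH2 link in one pot.

**Step 11**
Reactants: 22 (E)-5-[2,5-bis(tert-butyldimethylsilyloxy)-3-methylphenyl]-3-methylpent-3-en-1-ol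
Product: 23 (E)-5-[2,5-bis(tert-butyldimethylsilyloxy)-3-methylphenyl]-3-methylpent-3-enal
Conditions: Dess–Martin periodinane, NaHCO3, CH2Cl2, 0 °C; used at once
Reagents that add atoms: none
Why: Buffered Dess–Martin oxidation gives the β,γ-unsaturated aldehyde without base or acid strong enough to move the alkene into conjugation.

**Step 12**
Reactants: 16 (6S,10E)-11-iodo-2,6,10-trimethylundeca-2,10-dien-5-one; 23 (E)-5-[2,5-bis(tert-butyldimethylsilyloxy)-3-methylphenyl]-3-methylpent-3-enal
Product: 24 (2E,5S,6E,11S)-1-[2,5-bis(tert-butyldimethylsilyloxy)-3-methylphenyl]-5-hydroxy-3,7,11,15-tetramethylhexadeca-2,6,14-trien-12-one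
Conditions: CrCl2 (10 mol%), N-[2-(4-isopropyl-4,5-dihydrooxazol-2-yl)-6-methylphenyl]methanesulfonamide (11 mol%, antipode giving the (5'S)-carbinol), 1,8-bis(dimethylamino)naphthalene (11 mol%), NiCl2(2,9-dimethyl-1,10-phenanthroline) (2 mol%), Mn, Cp2ZrCl2, LiCl, MeCN, rt
Reagents that add atoms: none
Why: Catalytic asymmetric Nozaki–Hiyama–Kishi coupling: nickel activates the vinyl iodide with retention of the E geometry, the alkenylchromium species adds only to the aldehyde (the ketone and its α-stereocentre are untouched), and the chromium-bound chiral sulfonamide ligand sets C5' as S.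

**Step 13**
Reactants: 24 (2E,5S,6E,11S)-1-[2,5-bis(tert-butyldimethylsilyloxy)-3-methylphenyl]-5-hydroxy-3,7,11,15-tetramethylhexadeca-2,6,14-trien-12-one
Product: 25 (2E,5S,6E,11S)-1-[2,5-bis(tert-butyldimethylsilyloxy)-3-methylphenyl]-3,7,11,15-tetramethyl-12-oxohexadeca-2,6,14-trien-5-yl acetate
Conditions: Ac2O, pyridine, DMAP (cat.), CH2Cl2, 0 °C
Reagents that add atoms: acetic anhydride (Ac2O), CC(=O)OC(C)=O
Why: DMAP-catalysed O-acylation of the secondary allylic alcohol proceeds with retention at C5' and is too weakly basic to epimerise C11'.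

**Step 14**
Reactants: 25 (2E,5S,6E,11S)-1-[2,5-bis(tert-butyldimethylsilyloxy)-3-methylphenyl]-3,7,11,15-tetramethyl-12-oxohexadeca-2,6,14-trien-5-yl acetate
Product: 26 (2E,5S,6E,11S)-1-(2,5-dihydroxy-3-methylphenyl)-3,7,11,15-tetramethyl-12-oxohexadeca-2,6,14-trien-5-yl acetate (CNP0102989.1)
Conditions: HF·pyridine, pyridine, THF, 0 °C → rt; degassed work-up
Reagents that add atoms: none
Why: Fluoride cleavage of the two aryl silyl ethers under mildly acidic conditions leaves the allylic acetate, the β,γ-unsaturated ketone and both stereocentres untouched.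

**Compound list**

1 | cis-2,6-dimethylcyclohexanone (meso, 2R,6S) | C[C@H]1CCC[C@@H](C)C1=O | starting material
2 | lithium (S)-2,6-dimethylcyclohex-1-en-1-olate | [Li+].[O-]C1=C(C)CCC[C@@H]1C | intermediate
3 | (S)-2,6-dimethylcyclohex-1-en-1-yl trifluoromethanesulfonate | CC1=C(OS(=O)(=O)C(F)(F)F)[C@@H](C)CCC1 | intermediate
4 | (S)-1,3-dimethylcyclohex-1-ene | CC1=C[C@@H](C)CCC1 | intermediate
5 | ozonide of 4, (2S)-2,6-dimethyl-7,8,9-trioxabicyclo[4.2.1]nonane (ozonide centres mixed) | CC12CCC[C@H](C)C(OO1)O2 | intermediate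
6 | (S)-2-methyl-6-oxoheptanal | CC(=O)CCC[C@H](C)C=O | intermediate
7 | 1-chloro-3-methylbut-2-ene (prenyl chloride) | CC(C)=CCCl | starting material
8 | (3-methylbut-2-en-1-yl)barium chloride | CC(C)=CC[Ba]Cl | intermediate
9 | chlorobarium alkoxide of (6S)-7-hydroxy-6,10-dimethylundec-9-en-2-one | CC(=O)CCC[C@H](C)C(CC=C(C)C)O[Ba]Cl | intermediate
10 | (6S)-6,10-dimethyl-7-[(triethylsilyl)oxy]undec-9-en-2-one (C7 epimers) | CC(=O)CCC[C@H](C)C(CC=C(C)C)O[Si](CC)(CC)CC | intermediate
11 | diethyl (6S)-6,10-dimethyl-7-[(triethylsilyl)oxy]undeca-1,9-dien-2-yl phosphate | C=C(OP(=O)(OCC)OCC)CCC[C@H](C)C(CC=C(C)C)O[Si](CC)(CC)CC | intermediate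
12 | triethyl{[(6S)-6,10-dimethylundec-9-en-1-yn-7-yl]oxy}silane | C#CCCC[C@H](C)C(CC=C(C)C)O[Si](CC)(CC)CC | intermediate
13 | dimethyl{(1E,6S)-2,6,10-trimethyl-7-[(triethylsilyl)oxy]undeca-1,9-dien-1-yl}aluminium | C[Al](C)/C=C(\C)CCC[C@H](C)C(CC=C(C)C)O[Si](CC)(CC)CC | intermediate
14 | triethyl{[(1E,6S)-1-iodo-2,6,10-trimethylundeca-1,9-dien-7-yl]oxy}silane | I/C=C(\C)CCC[C@H](C)C(CC=C(C)C)O[Si](CC)(CC)CC | intermediate
15 | (1E,6S)-1-iodo-2,6,10-trimethylundeca-1,9-dien-7-ol (C7 epimers) | I/C=C(\C)CCC[C@H](C)C(O)CC=C(C)C | intermediate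
16 | (6S,10E)-11-iodo-2,6,10-trimethylundeca-2,10-dien-5-one | I/C=C(\C)CCC[C@H](C)C(=O)CC=C(C)C | intermediate
17 | 2,6-dimethylbenzene-1,4-diol (2,6-dimethylhydroquinone) | Cc1cc(O)cc(C)c1O | starting material
18 | [(2,6-dimethyl-1,4-phenylene)bis(oxy)]bis(tert-butyldimethylsilane) | Cc1cc(O[Si](C)(C)C(C)(C)C)cc(C)c1O[Si](C)(C)C(C)(C)C | intermediate
19 | {[2-(bromomethyl)-6-methyl-1,4-phenylene]bis(oxy)}bis(tert-butyldimethylsilane) | Cc1cc(O[Si](C)(C)C(C)(C)C)cc(CBr)c1O[Si](C)(C)C(C)(C)C | intermediate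
20 | but-3-yn-1-ol | C#CCCO | starting material
21 | (E)-alkenylalane from 20, dimethylaluminium 4-(dimethylalumanyl)-3-methylbut-3-en-1-olate | C[Al](C)/C=C(\C)CCO[Al](C)C | intermediate
22 | (E)-5-[2,5-bis(tert-butyldimethylsilyloxy)-3-methylphenyl]-3-methylpent-3-en-1-ol | OCC/C(C)=C/Cc1cc(O[Si](C)(C)C(C)(C)C)cc(C)c1O[Si](C)(C)C(C)(C)C | intermediate
23 | (E)-5-[2,5-bis(tert-butyldimethylsilyloxy)-3-methylphenyl]-3-methylpent-3-enal | O=CC/C(C)=C/Cc1cc(O[Si](C)(C)C(C)(C)C)cc(C)c1O[Si](C)(C)C(C)(C)C | intermediate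
24 | (2E,5S,6E,11S)-1-[2,5-bis(tert-butyldimethylsilyloxy)-3-methylphenyl]-5-hydroxy-3,7,11,15-tetramethylhexadeca-2,6,14-trien-12-one | O[C@H](/C=C(\C)CCC[C@H](C)C(=O)CC=C(C)C)C/C(C)=C/Cc1cc(O[Si](C)(C)C(C)(C)C)cc(C)c1O[Si](C)(C)C(C)(C)C | intermediate
25 | (2E,5S,6E,11S)-1-[2,5-bis(tert-butyldimethylsilyloxy)-3-methylphenyl]-3,7,11,15-tetramethyl-12-oxohexadeca-2,6,14-trien-5-yl acetate | CC(=O)O[C@H](/C=C(\C)CCC[C@H](C)C(=O)CC=C(C)C)C/C(C)=C/Cc1cc(O[Si](C)(C)C(C)(C)C)cc(C)c1O[Si](C)(C)C(C)(C)C | intermediate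
26 | (2E,5S,6E,11S)-1-(2,5-dihydroxy-3-methylphenyl)-3,7,11,15-tetramethyl-12-oxohexadeca-2,6,14-trien-5-yl acetate (CNP0102989.1) | CC(=O)O[C@H](/C=C(\C)CCC[C@H](C)C(=O)CC=C(C)C)C/C(C)=C/Cc1cc(O)cc(C)c1O | target

**Step count and risks**

Total: 14 steps. Longest linear sequence: 10 steps (1–7, then 12–14); the arene branch (8–11) joins at step 12.

The three steps most likely to fail:

Step 1 (enantioselectivity of the deprotonation under external triflimide quench, and the need for isomerically pure cis ketone). Fallback: the symmetry is broken by oxygen insertion instead of enolisation. Setting out from 1, a Baeyer–Villiger monooxygenase (cyclohexanone monooxygenase in whole cells, O2, glucose; enzyme or its enantiocomplementary relative chosen so that the (R)-configured α-carbon migrates) gives (3S,7R)-3,7-dimethyloxepan-2-one F1. LiAlH4 in THF opens it to (2S,6R)-2-methylheptane-1,6-diol F2, and a double Swern oxidation (DMSO, (COCl)2, then iPr2NEt, −78 °C) comes back to the route at 6, bypassing 3 and 4.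

Step 4 (aldehyde-over-ketone and α-over-γ selectivity of the barium reagent on an epimerisable aldehyde). Fallback: the prenyl group is built by metathesis instead of by a prenyl nucleophile. Setting out from 6, allylboronic acid pinacol ester (CH2Cl2, rt) adds only to the aldehyde and gives (6S)-7-hydroxy-6-methyldec-9-en-2-one F3. TESCl and imidazole give (6S)-6-methyl-7-[(triethylsilyl)oxy]dec-9-en-2-one F4, and cross-metathesis with 2-methylbut-2-ene (second-generation Grubbs catalyst, 40 °C) comes back to the route at 10.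

Step 12 (level of ligand control at C5' on a sensitive β,γ-unsaturated aldehyde; the remote C5'/C11' diastereomers are hard to separate). Fallback: C5' is set by reagent-controlled ketone reduction instead of by the chromium ligand. Setting out from 14 (isolated by leaving out the HCl treatment of step 6) and 23, a ligand-free coupling (CrCl2, NiCl2 cat., DMSO, rt) gives the C5'-epimeric alcohol (2E,6E,11S)-1-[2,5-bis(tert-butyldimethylsilyloxy)-3-methylphenyl]-3,7,11,15-tetramethyl-12-[(triethylsilyl)oxy]hexadeca-2,6,14-trien-5-ol F5. Dess–Martin oxidation gives the corresponding hexadeca-2,6,14-trien-5-one F6. Corey–Bakshi–Shibata reduction ((R)-2-methyl-CBS-oxazaborolidine, catecholborane, toluene, −78 °C; alkenyl as the large group) gives the (5S)-alcohol F7. Ac2O/pyridine gives the (5S)-acetate F8, AcOH/THF/H2O removes only the TES group to give the (5S)-acetoxy C12' alcohol F9, and Dess–Martin oxidation comes back to the route at 25.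

**Further compounds**

F1 | step 1 | (3S,7R)-3,7-dimethyloxepan-2-one | O=C1O[C@H](C)CCC[C@@H]1C
F2 | step 1 | (2S,6R)-2-methylheptane-1,6-diol | C[C@@H](O)CCC[C@H](C)CO
F3 | step 4 | (6S)-7-hydroxy-6-methyldec-9-en-2-one (C7 epimers) | CC(=O)CCC[C@H](C)C(O)CC=C
F4 | step 4 | (6S)-6-methyl-7-[(triethylsilyl)oxy]dec-9-en-2-one (C7 epimers) | CC(=O)CCC[C@H](C)C(CC=C)O[Si](CC)(CC)CC
F5 | step 12 | (2E,6E,11S)-1-[2,5-bis(tert-butyldimethylsilyloxy)-3-methylphenyl]-3,7,11,15-tetramethyl-12-[(triethylsilyl)oxy]hexadeca-2,6,14-trien-5-ol (C5 and C12 epimers) | OC(/C=C(\C)CCC[C@H](C)C(CC=C(C)C)O[Si](CC)(CC)CC)C/C(C)=C/Cc1cc(O[Si](C)(C)C(C)(C)C)cc(C)c1O[Si](C)(C)C(C)(C)C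
F6 | step 12 | (2E,6E,11S)-1-[2,5-bis(tert-butyldimethylsilyloxy)-3-methylphenyl]-3,7,11,15-tetramethyl-12-[(triethylsilyl)oxy]hexadeca-2,6,14-trien-5-one | O=C(/C=C(\C)CCC[C@H](C)C(CC=C(C)C)O[Si](CC)(CC)CC)C/C(C)=C/Cc1cc(O[Si](C)(C)C(C)(C)C)cc(C)c1O[Si](C)(C)C(C)(C)C
F7 | step 12 | (2E,5S,6E,11S)-1-[2,5-bis(tert-butyldimethylsilyloxy)-3-methylphenyl]-3,7,11,15-tetramethyl-12-[(triethylsilyl)oxy]hexadeca-2,6,14-trien-5-ol | O[C@H](/C=C(\C)CCC[C@H](C)C(CC=C(C)C)O[Si](CC)(CC)CC)C/C(C)=C/Cc1cc(O[Si](C)(C)C(C)(C)C)cc(C)c1O[Si](C)(C)C(C)(C)C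
F8 | step 12 | (2E,5S,6E,11S)-1-[2,5-bis(tert-butyldimethylsilyloxy)-3-methylphenyl]-3,7,11,15-tetramethyl-12-[(triethylsilyl)oxy]hexadeca-2,6,14-trien-5-yl acetate | CC(=O)O[C@H](/C=C(\C)CCC[C@H](C)C(CC=C(C)C)O[Si](CC)(CC)CC)C/C(C)=C/Cc1cc(O[Si](C)(C)C(C)(C)C)cc(C)c1O[Si](C)(C)C(C)(C)C
F9 | step 12 | (2E,5S,6E,11S)-1-[2,5-bis(tert-butyldimethylsilyloxy)-3-methylphenyl]-12-hydroxy-3,7,11,15-tetramethylhexadeca-2,6,14-trien-5-yl acetate | CC(=O)O[C@H](/C=C(\C)CCC[C@H](C)C(O)CC=C(C)C)C/C(C)=C/Cc1cc(O[Si](C)(C)C(C)(C)C)cc(C)c1O[Si](C)(C)C(C)(C)C
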